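## Retrosynthetic overview

1. Cembrane numbering is used throughout: C1 (ring-fusion CH), C2 (lactone O–CH), C3=C4 (C18 on C4), C6 (OAc), C7=C8, C10 (OH), C11=C12, C13, C14, and the lactone C15(=C17H2)–C16(=O)–O–C2. The route rests on one feature: the C2 oxygen and the C18 methyl carbon are cis across C3=C4, so an O–C18(=O) ester ties them into a butenolide (O, C2, C3, C4, C18) that can hold no other geometry.
2. Target ⇐ oxidative C2/C16 lactonisation and PMB/TBS/acetate adjustment ⇐ bridging butenolide whose C18 carbonyl is taken down to CH3 (i-Bu2AlH, chloride, LiBHEt3).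
3. Bridged butenolide and 14-membered carbocycle ⇐ one ring-closing metathesis (C2 vinyl with C4 methylene) across a 15-membered macrolactone ⇐ Yamaguchi closure of C2–O–C18.
4. Seco acid ⇐ C5–C6 by catalytic asymmetric 2-(ethoxycarbonyl)allylation of a C6 enal and C9–C10 by asymmetric propargylboration of a C10 enal; both E-trisubstituted alkenes come from Zr-catalysed methylalumination/hydroxymethylation of terminal alkynes.
5. C1/C2 ⇐ anti conjugate addition to (R)-5-(hydroxymethyl)butenolide. Ring order: chiral-pool γ-lactone (opened in step 7), 15-membered lactone, butenolide and carbocycle together, then the α-methylene-γ-lactone.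

Key step: step 21

Assumption: (R)-5-(hydroxymethyl)furan-2(5H)-one is taken as a catalogue chiral-pool lactone, and the facial sense quoted for the catalysts of steps 12 and 16 is assigned by analogy with aryl and alkenyl aldehydes; the antipodal catalyst would be used if Mosher ester analysis showed the opposite sense.

## Route

Step 1
Reactants: 1 (R)-5-(hydroxymethyl)furan-2(5H)-one
Product: 2 (R)-5-[(tert-butyldimethylsilyloxy)methyl]furan-2(5H)-one
Conditions: TBSCl, imidazole, DMF, 0 °C to rt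
Reagents that add atoms: tert-butyldimethylsilyl chloride, CC(C)(C)[Si](C)(C)Cl
Why: Silyl ether formation at the primary alcohol should be clean, and the bulky CH2OTBS group is what later shields one face of the butenolide.

Step 2
Reactants: 2 (R)-5-[(tert-butyldimethylsilyloxy)methyl]furan-2(5H)-one; 3 (4-bromobut-1-yn-1-yl)trimethylsilane
Product: 6 (4R,5R)-5-[(tert-butyldimethylsilyloxy)methyl]-4-[4-(trimethylsilyl)but-3-yn-1-yl]oxolan-2-one, via Grignard reagent 4 (not isolated), via silyl ketene acetal 5 (not isolated)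
Conditions: 3, Mg, THF, rt; then CuBr·SMe2 (10 mol%), Me3SiCl, 2, THF, −78 °C; aq. NH4Cl
Reagents that add atoms: none
Why: Copper-catalysed conjugate addition of the Grignard reagent, accelerated by Me3SiCl, should deliver the chain to C1 on the face anti to the C2 CH2OTBS group, which sets C1 (R) and the trans C1/C2 relationship.

Step 3
Reactants: 6 trans-lactone TBS ether
Product: 7 (4R,5R)-5-(hydroxymethyl)-4-[4-(trimethylsilyl)but-3-yn-1-yl]oxolan-2-one
Conditions: CSA (10 mol%), MeOH, 0 °C to rt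
Reagents that add atoms: none
Why: Acid-catalysed methanolysis cleaves the primary TBS ether, while the alkynyl C–Si bond and the γ-lactone (favoured over its open methyl ester) should survive.

Step 4
Reactants: 7 hydroxymethyl lactone
Product: 8 (2R,3R)-5-oxo-3-[4-(trimethylsilyl)but-3-yn-1-yl]oxolane-2-carbaldehyde
Conditions: Dess–Martin periodinane, NaHCO3, CH2Cl2, 0 °C
Reagents that add atoms: none
Why: Dess–Martin oxidation under buffered, non-basic conditions should give the α-oxygenated aldehyde without epimerising C2.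

Step 5
Reactants: 8 lactone aldehyde
Product: 9 (4R,5S)-5-ethenyl-4-[4-(trimethylsilyl)but-3-yn-1-yl]oxolan-2-one
Conditions: Ph3PCH3Br, NaN(SiMe3)2, THF, −78 to 0 °C
Reagents that add atoms: methyltriphenylphosphonium bromide, C[P+](c1ccccc1)(c1ccccc1)c1ccccc1.[Br-]
Why: Wittig methylenation at low temperature is faster at the aldehyde than at the lactone carbonyl and should install the C2 vinyl group (C3) with C2 intact.

Step 6
Reactants: 9 vinyl lactone
Product: 12 (4R,5S)-5-ethenyl-3-methylidene-4-[4-(trimethylsilyl)but-3-yn-1-yl]oxolan-2-one, via Mannich base 10 (not isolated), via ammonium iodide 11 (not isolated)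
Conditions: LiN(i-Pr)2, THF, −78 °C; CH2=NMe2+ I−, to rt; MeI, MeOH, rt; aq. NaHCO3, CH2Cl2
Reagents that add atoms: Eschenmoser's salt (N,N-dimethylmethyleneiminium iodide), C=[N+](C)C.[I-]
Why: Mannich aminomethylation of the lactone enolate at C15, quaternisation and base-induced loss of trimethylamine should give the exocyclic C15=C17 alkene without touching C1 or C2.

Step 7
Reactants: 12 α-methylene lactone
Product: 13 (3S,4R)-4-(3-hydroxyprop-1-en-2-yl)-8-(trimethylsilyl)oct-1-en-7-yn-3-ol (C2-OH/C16-OH diol)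
Conditions: i-Bu2AlH, CH2Cl2, −78 to 0 °C; aq. sodium potassium tartrate
Reagents that add atoms: none
Why: Excess i-Bu2AlH reduces the lactone by 1,2-addition through the lactol to the 2-methylene-1,4-diol, freeing C2-OH and C16-OH.

Step 8
Reactants: 13 C2/C16 diol
Product: 15 C16-OTBS C2-OTES bis-silyl ether of 13, via mono-TBS ether 14 (not isolated)
Conditions: TBSCl (1.05 equiv), imidazole, CH2Cl2, −20 °C; then Et3SiCl, DMAP, rt
Reagents that add atoms: tert-butyldimethylsilyl chloride, CC(C)(C)[Si](C)(C)Cl; triethylsilyl chloride, CC[Si](Cl)(CC)CC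
Why: The primary allylic hydroxyl is silylated much faster than the hindered secondary one, so sequential silylation should put TBS on C16-O and the more labile TES on C2-O.

Step 9
Reactants: 15 bis-silyl ether with TMS-alkyne
Product: 16 terminal alkyne (C11≡C12, C2-OTES, C16-OTBS; 1R,2S)
Conditions: K2CO3, MeOH, rt
Reagents that add atoms: none
Why: Methanolic carbonate protodesilylates the alkynyl silane selectively, since TES and TBS ethers are stable to it.

Step 10
Reactants: 16 terminal alkyne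
Product: 19 (E)-allylic alcohol (C10-OH, CH3 on C12), via alkenylalane 17 (not isolated), via lithium alanate 18 (not isolated)
Conditions: Me3Al, Cp2ZrCl2 (25 mol%), CH2Cl2, 0 °C to rt; then n-BuLi, THF, −78 °C; (CH2O)n, to rt
Reagents that add atoms: trimethylaluminium, C[Al](C)C; paraformaldehyde (as formaldehyde), C=O
Why: Zirconium-catalysed carboalumination (Negishi) adds CH3 and Al syn across the terminal alkyne with CH3 on C12, much faster than it touches the hindered alkenes, and the alanate is hydroxymethylated with retention, so the E-C11=C12 alkene and C10 should result.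

Step 11
Reactants: 19 (E)-allylic alcohol
Product: 20 (E)-enal (C10 aldehyde)
Conditions: MnO2, CH2Cl2, rt
Reagents that add atoms: none
Why: MnO2 oxidises only the primary allylic alcohol and should give the E-enal without isomerisation.

Step 12
Reactants: 20 (E)-enal; 21 allenylboronic acid pinacol ester
Product: 23 (10S)-homopropargylic alcohol, via pinacol borate 22 (not isolated)
Conditions: (S)-TRIP (5 mol%), 4 Å molecular sieves, toluene, 0 °C; aqueous work-up
Reagents that add atoms: none
Why: Chiral phosphoric acid-catalysed propargylboration runs through a closed six-membered transition state in which the (S)-catalyst should direct γ-attack of the allenylboronate to the Si face of the enal, forming C9–C10 and setting C10 (S).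

Step 13
Reactants: 23 (10S)-homopropargylic alcohol
Product: 24 (10S)-PMB ether
Conditions: NaH, 4-methoxybenzyl chloride, n-Bu4NI (cat.), THF/DMF, 0 °C to rt
Reagents that add atoms: 4-methoxybenzyl chloride, COc1ccc(CCl)cc1
Why: Williamson etherification of the secondary alkoxide leaves the silyl ethers alone and avoids acid that could ionise the allylic alcohol.

Step 14
Reactants: 24 PMB ether alkyne
Product: 27 (E)-allylic alcohol (C6-OH, CH3 on C8), via alkenylalane 25 (not isolated), via lithium alanate 26 (not isolated)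
Conditions: Me3Al, Cp2ZrCl2 (25 mol%), CH2Cl2, 0 °C to rt; then n-BuLi, THF, −78 °C; (CH2O)n, to rt
Reagents that add atoms: trimethylaluminium, C[Al](C)C; paraformaldehyde (as formaldehyde), C=O
Why: A second Negishi carboalumination/hydroxymethylation, on a homopropargylic ether that is a standard substrate, should build the E-C7=C8 alkene and C6 as in step 10.

Step 15
Reactants: 27 (E)-allylic alcohol
Product: 28 (E)-enal (C6 aldehyde)
Conditions: MnO2, CH2Cl2, rt
Reagents that add atoms: none
Why: Selective MnO2 oxidation of the primary allylic alcohol gives the C6 enal.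

Step 16
Reactants: 28 (E)-enal; 29 ethyl 2-(bromomethyl)acrylate
Product: 30 ethyl (6S)-γ-hydroxy-α-methylene ester
Conditions: CrCl2 (10 mol%), chiral carbazole bis(oxazoline) ligand (12 mol%), Mn, Cp2ZrCl2, i-Pr2NEt, THF, rt; aq. NaHCO3
Reagents that add atoms: none
Why: In this catalytic asymmetric Nozaki–Hiyama–Kishi allylation the ligand-bound allylchromium from 29 adds through a chair transition state to the Si face of the enal, which should set C6 (S) and install C5, C4 and C18, while the neutral work-up leaves the ethyl γ-hydroxy ester unlactonised.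

Step 17
Reactants: 30 γ-hydroxy ester
Product: 31 C6-OTBS ethyl ester
Conditions: TBSOTf, 2,6-lutidine, CH2Cl2, −78 °C
Reagents that add atoms: tert-butyldimethylsilyl triflate, CC(C)(C)[Si](C)(C)OS(=O)(=O)C(F)(F)F
Why: Silylation with the silyl triflate at −78 °C is much faster than lactonisation, so C6-O is capped before it can attack C18.

Step 18
Reactants: 31 fully protected ethyl ester
Product: 32 C2-hydroxy ethyl ester
Conditions: PPTS, MeOH/CH2Cl2, 0 °C
Reagents that add atoms: none
Why: Mild acid methanolysis should remove the secondary TES ether at C2, which is far more labile than the TBS and PMB ethers.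

Step 19
Reactants: 32 C2-hydroxy ethyl ester
Product: 33 seco acid (C18 acid, C2-OH)
Conditions: LiOH, THF/MeOH/H2O, rt; then aq. HCl to pH 4
Reagents that add atoms: lithium hydroxide, [Li+].[OH-]
Why: Saponification of the ethyl 2-substituted acrylate leaves the silyl and PMB ethers intact and gives the hydroxy acid.

Step 20
Reactants: 33 seco acid
Product: 35 15-membered macrolactone (C2–O–C18; C2 vinyl, C4 methylene), via mixed anhydride 34 (not isolated)
Conditions: 2,4,6-Cl3C6H2COCl, Et3N, THF, rt; then slow addition to DMAP, toluene, 70 °C (1 mM)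
Reagents that add atoms: none
Why: In the Yamaguchi macrolactonisation the mixed anhydride is opened by DMAP and the acylpyridinium is trapped by the C2 hydroxyl under high dilution, with the two E alkenes limiting the conformations of the chain.

Step 21
Reactants: 35 15-membered macrolactone
Product: 36 bridged butenolide (14-membered carbocycle with C2–O–C18(=O) bridge)
Conditions: second-generation Grubbs catalyst (H2IMes)(PCy3)Cl2Ru=CHPh (10 mol%), toluene (1 mM), 80 °C, argon sparge
Reagents that add atoms: none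
Why: The ruthenium benzylidene exchanges onto the only monosubstituted alkene, the C2 vinyl group, and the alkylidene at C3 adds to the C4 methylene of the 2-substituted acrylate through a ruthenacyclobutane whose cycloreversion forms C3=C4 and, on turnover, releases ethylene. The closest known reaction is ring-closing metathesis of 2-substituted acrylates of secondary allylic alcohols to α-substituted butenolides; here the same diene ester sits inside a macrolactone. The butenolide (O, C2, C3, C4, C18) is closed as a five-membered ring from a diene whose two alkene carbons are held 1,4 to each other by the ester, and the 14-membered carbocycle C1–C14 is closed by the same bond as a one-carbon transannular bridge across the 15-membered lactone, so no macrocyclic alkene-forming event takes place. No stereocentre is formed; the alkene geometry is controlled by the five-membered ring, which can only hold C2 and C18 cis, and that is the E alkene of the carbocycle. The step needs site selectivity, which is secured because the trisubstituted alkenes and the 1,1-disubstituted C15=C17 alkene do not take up the catalyst and pairing C3 with C17 would give a cyclobutene, and it needs closure to outrun dimerisation, which dilution and the proximity of C3 and C4 should secure. The ester has to rotate about C18–O into the arrangement found in small-ring lactones before the ring can close, which is why the reaction is run hot.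

Step 22
Reactants: 36 bridged butenolide
Product: 37 (Z)-ene-diol (C2-OH, C18-OH)
Conditions: i-Bu2AlH, CH2Cl2, −78 to −20 °C; aq. sodium potassium tartrate
Reagents that add atoms: none
Why: i-Bu2AlH reduces the butenolide carbonyl by 1,2-addition through the lactol to the ene-1,4-diol, so the C3=C4 geometry fixed in step 21 is carried into the open form.

Step 23
Reactants: 37 ene-diol
Product: 40 C18 chloride C2-OTES ether, via mesylate 38 (not isolated), via chloro alcohol 39 (not isolated)
Conditions: MsCl, 2,4,6-collidine, LiCl, DMF, 0 °C; then imidazole, Et3SiCl, 0 °C to rt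
Reagents that add atoms: lithium chloride, [Li+].[Cl-]; triethylsilyl chloride, CC[Si](Cl)(CC)CC
Why: The primary allylic hydroxyl at C18 is mesylated selectively and displaced in the flask by chloride (SN2), and silylation of C2-O removes the alkoxide that could otherwise close a 2,5-dihydrofuran onto C18 in the next step.

Step 24
Reactants: 40 allylic chloride
Product: 41 C18-methyl carbocycle (C2-OTES, C16-OTBS, C6-OTBS, C10-OPMB)
Conditions: LiBHEt3, THF, 0 °C
Reagents that add atoms: none
Why: SN2 displacement of the primary allylic chloride by hydride should give the C18 methyl group without allylic transposition and with the E-C3=C4 geometry retained.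

Step 25
Reactants: 41 C18-methyl carbocycle
Product: 42 C2-OH/C16-OH diol (C6-OTBS, C10-OPMB)
Conditions: HF·pyridine, pyridine, THF, 0 °C
Reagents that add atoms: none
Why: Buffered HF·pyridine cleaves the TES ether and the primary allylic TBS ether much faster than the secondary TBS ether at C6, freeing C2-OH and C16-OH together.

Step 26
Reactants: 42 C2/C16 diol
Product: 45 α-methylene-γ-butyrolactone (C6-OTBS, C10-OPMB), via hydroxy enal 43 (not isolated), via lactol 44 (not isolated)
Conditions: TEMPO (20 mol%), PhI(OAc)2, CH2Cl2, rt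
Reagents that add atoms: none
Why: In this TEMPO/PhI(OAc)2 oxidative lactonisation the primary allylic alcohol is oxidised selectively to the enal, which C2-OH traps as the five-membered lactol, and a second oxidation gives the lactone.

Step 27
Reactants: 45 protected lactone
Product: 46 C6 alcohol (C10-OPMB)
Conditions: HF·pyridine, THF, rt
Reagents that add atoms: none
Why: Longer exposure to HF·pyridine removes the secondary TBS ether at C6 under conditions that the α-methylene lactone and the PMB ether tolerate.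

Step 28
Reactants: 46 C6 alcohol
Product: 47 C6 acetate (C10-OPMB)
Conditions: Ac2O, pyridine, DMAP (cat.), CH2Cl2, 0 °C
Reagents that add atoms: acetic anhydride, CC(=O)OC(C)=O
Why: Acetylation of the only free hydroxyl gives the C6 acetate.

Step 29
Reactants: 47 C6 acetate PMB ether
Product: 48 target CNP0168244.1
Conditions: DDQ, CH2Cl2/pH 7 buffer, 0 °C
Reagents that add atoms: none
Why: Oxidative cleavage of the PMB ether with DDQ is compatible with the acetate, the α-methylene lactone and the trisubstituted alkenes and frees C10-OH.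

## Compound list

1 | (R)-5-(hydroxymethyl)furan-2(5H)-one | O=C1C=C[C@H](CO)O1 | starting material
2 | (R)-5-[(tert-butyldimethylsilyloxy)methyl]furan-2(5H)-one | O=C1C=C[C@H](CO[Si](C)(C)C(C)(C)C)O1 | intermediate
3 | (4-bromobut-1-yn-1-yl)trimethylsilane | C[Si](C)(C)C#CCCBr | starting material
4 | [4-(trimethylsilyl)but-3-yn-1-yl]magnesium bromide | C[Si](C)(C)C#CCC[Mg]Br | intermediate (not isolated)
5 | (4R,5R)-5-[(tert-butyldimethylsilyloxy)methyl]-2-(trimethylsilyloxy)-4-[4-(trimethylsilyl)but-3-yn-1-yl]-4,5-dihydrofuran | C[Si](C)(C)OC1=C[C@@H](CCC#C[Si](C)(C)C)[C@H](CO[Si](C)(C)C(C)(C)C)O1 | intermediate (not isolated)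
6 | (4R,5R)-5-[(tert-butyldimethylsilyloxy)methyl]-4-[4-(trimethylsilyl)but-3-yn-1-yl]oxolan-2-one | O=C1C[C@@H](CCC#C[Si](C)(C)C)[C@H](CO[Si](C)(C)C(C)(C)C)O1 | intermediate
7 | (4R,5R)-5-(hydroxymethyl)-4-[4-(trimethylsilyl)but-3-yn-1-yl]oxolan-2-one | O=C1C[C@@H](CCC#C[Si](C)(C)C)[C@H](CO)O1 | intermediate
8 | (2R,3R)-5-oxo-3-[4-(trimethylsilyl)but-3-yn-1-yl]oxolane-2-carbaldehyde | O=C1C[C@@H](CCC#C[Si](C)(C)C)[C@H](C=O)O1 | intermediate
9 | (4R,5S)-5-ethenyl-4-[4-(trimethylsilyl)but-3-yn-1-yl]oxolan-2-one | O=C1C[C@@H](CCC#C[Si](C)(C)C)[C@H](C=C)O1 | intermediate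
10 | (4R,5S)-3-[(dimethylamino)methyl]-5-ethenyl-4-[4-(trimethylsilyl)but-3-yn-1-yl]oxolan-2-one (C3 epimers) | O=C1C(CN(C)C)[C@@H](CCC#C[Si](C)(C)C)[C@H](C=C)O1 | intermediate (not isolated)
11 | trimethylammonium iodide of 10 | O=C1C(C[N+](C)(C)C)[C@@H](CCC#C[Si](C)(C)C)[C@H](C=C)O1.[I-] | intermediate (not isolated)
12 | (4R,5S)-5-ethenyl-3-methylidene-4-[4-(trimethylsilyl)but-3-yn-1-yl]oxolan-2-one | C=C1C(=O)O[C@@H](C=C)[C@@H]1CCC#C[Si](C)(C)C | intermediate
13 | (3S,4R)-4-(3-hydroxyprop-1-en-2-yl)-8-(trimethylsilyl)oct-1-en-7-yn-3-ol | C[Si](C)(C)C#CCC[C@@H]([C@H](C=C)O)C(=C)CO | intermediate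
14 | C16 mono-TBS ether of 13 | C[Si](C)(C)C#CCC[C@@H]([C@H](C=C)O)C(=C)CO[Si](C)(C)C(C)(C)C | intermediate (not isolated)
15 | C16-OTBS, C2-OTES ether of 13 | C[Si](C)(C)C#CCC[C@@H]([C@H](C=C)O[Si](CC)(CC)CC)C(=C)CO[Si](C)(C)C(C)(C)C | intermediate
16 | terminal alkyne, C2-OTES, C16-OTBS (1R,2S) | C#CCC[C@@H]([C@H](C=C)O[Si](CC)(CC)CC)C(=C)CO[Si](C)(C)C(C)(C)C | intermediate
17 | (E)-alkenyldimethylalane (Al on C11, CH3 on C12) | C[Al](C)/C=C(\C)CC[C@@H]([C@H](C=C)O[Si](CC)(CC)CC)C(=C)CO[Si](C)(C)C(C)(C)C | intermediate (not isolated)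
18 | lithium butyl(alkenyl)dimethylalanate from 17 | [Li+].CCCC[Al-](C)(C)/C=C(\C)CC[C@@H]([C@H](C=C)O[Si](CC)(CC)CC)C(=C)CO[Si](C)(C)C(C)(C)C | intermediate (not isolated)
19 | (E)-allylic alcohol, C10-OH | OC/C=C(\C)CC[C@@H]([C@H](C=C)O[Si](CC)(CC)CC)C(=C)CO[Si](C)(C)C(C)(C)C | intermediate
20 | (E)-enal, C10 aldehyde | O=C/C=C(\C)CC[C@@H]([C@H](C=C)O[Si](CC)(CC)CC)C(=C)CO[Si](C)(C)C(C)(C)C | intermediate
21 | allenylboronic acid pinacol ester | C=C=CB1OC(C)(C)C(C)(C)O1 | starting material
22 | C10 O-pinacol borate of 23 | C#CC[C@H](OB1OC(C)(C)C(C)(C)O1)/C=C(\C)CC[C@@H]([C@H](C=C)O[Si](CC)(CC)CC)C(=C)CO[Si](C)(C)C(C)(C)C | intermediate (not isolated)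
23 | (10S)-homopropargylic alcohol | C#CC[C@H](O)/C=C(\C)CC[C@@H]([C@H](C=C)O[Si](CC)(CC)CC)C(=C)CO[Si](C)(C)C(C)(C)C | intermediate
24 | (10S)-PMB ether, terminal alkyne | C#CC[C@H](OCc1ccc(OC)cc1)/C=C(\C)CC[C@@H]([C@H](C=C)O[Si](CC)(CC)CC)C(=C)CO[Si](C)(C)C(C)(C)C | intermediate
25 | (E)-alkenyldimethylalane (Al on C7, CH3 on C8) | C[Al](C)/C=C(\C)C[C@H](OCc1ccc(OC)cc1)/C=C(\C)CC[C@@H]([C@H](C=C)O[Si](CC)(CC)CC)C(=C)CO[Si](C)(C)C(C)(C)C | intermediate (not isolated)
26 | lithium butyl(alkenyl)dimethylalanate from 25 | [Li+].CCCC[Al-](C)(C)/C=C(\C)C[C@H](OCc1ccc(OC)cc1)/C=C(\C)CC[C@@H]([C@H](C=C)O[Si](CC)(CC)CC)C(=C)CO[Si](C)(C)C(C)(C)C | intermediate (not isolated)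
27 | (E)-allylic alcohol, C6-OH | OC/C=C(\C)C[C@H](OCc1ccc(OC)cc1)/C=C(\C)CC[C@@H]([C@H](C=C)O[Si](CC)(CC)CC)C(=C)CO[Si](C)(C)C(C)(C)C | intermediate
28 | (E)-enal, C6 aldehyde | O=C/C=C(\C)C[C@H](OCc1ccc(OC)cc1)/C=C(\C)CC[C@@H]([C@H](C=C)O[Si](CC)(CC)CC)C(=C)CO[Si](C)(C)C(C)(C)C | intermediate
29 | ethyl 2-(bromomethyl)acrylate | C=C(CBr)C(=O)OCC | starting material
30 | ethyl (6S)-γ-hydroxy-α-methylene ester | CCOC(=O)C(=C)C[C@H](O)/C=C(\C)C[C@H](OCc1ccc(OC)cc1)/C=C(\C)CC[C@@H]([C@H](C=C)O[Si](CC)(CC)CC)C(=C)CO[Si](C)(C)C(C)(C)C | intermediate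
31 | C6-OTBS ethyl ester | CCOC(=O)C(=C)C[C@H](O[Si](C)(C)C(C)(C)C)/C=C(\C)C[C@H](OCc1ccc(OC)cc1)/C=C(\C)CC[C@@H]([C@H](C=C)O[Si](CC)(CC)CC)C(=C)CO[Si](C)(C)C(C)(C)C | intermediate
32 | C2-hydroxy ethyl ester | CCOC(=O)C(=C)C[C@H](O[Si](C)(C)C(C)(C)C)/C=C(\C)C[C@H](OCc1ccc(OC)cc1)/C=C(\C)CC[C@@H]([C@H](C=C)O)C(=C)CO[Si](C)(C)C(C)(C)C | intermediate
33 | seco acid | OC(=O)C(=C)C[C@H](O[Si](C)(C)C(C)(C)C)/C=C(\C)C[C@H](OCc1ccc(OC)cc1)/C=C(\C)CC[C@@H]([C@H](C=C)O)C(=C)CO[Si](C)(C)C(C)(C)C | intermediate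
34 | 2,4,6-trichlorobenzoic mixed anhydride of 33 | O=C(OC(=O)C(=C)C[C@H](O[Si](C)(C)C(C)(C)C)/C=C(\C)C[C@H](OCc1ccc(OC)cc1)/C=C(\C)CC[C@@H]([C@H](C=C)O)C(=C)CO[Si](C)(C)C(C)(C)C)c1c(Cl)cc(Cl)cc1Cl | intermediate (not isolated)
35 | 15-membered macrolactone (metathesis precursor) | C=C[C@@H]1OC(=O)C(=C)C[C@H](O[Si](C)(C)C(C)(C)C)/C=C(\C)C[C@H](OCc2ccc(OC)cc2)/C=C(\C)CC[C@@H]1C(=C)CO[Si](C)(C)C(C)(C)C | intermediate
36 | bridged butenolide (14-membered carbocycle, C2–O–C18 bridge) | O=C1O[C@H]2/C=C1/C[C@H](O[Si](C)(C)C(C)(C)C)/C=C(\C)C[C@H](OCc3ccc(OC)cc3)/C=C(\C)CC[C@@H]2C(=C)CO[Si](C)(C)C(C)(C)C | intermediate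
37 | (Z)-ene-diol, C2-OH and C18-OH | O[C@H]1/C=C(\CO)C[C@H](O[Si](C)(C)C(C)(C)C)/C=C(\C)C[C@H](OCc2ccc(OC)cc2)/C=C(\C)CC[C@@H]1C(=C)CO[Si](C)(C)C(C)(C)C | intermediate
38 | C18 mesylate of 37 | O[C@H]1/C=C(\COS(C)(=O)=O)C[C@H](O[Si](C)(C)C(C)(C)C)/C=C(\C)C[C@H](OCc2ccc(OC)cc2)/C=C(\C)CC[C@@H]1C(=C)CO[Si](C)(C)C(C)(C)C | intermediate (not isolated)
39 | C18 chloride, C2-OH | O[C@H]1/C=C(\CCl)C[C@H](O[Si](C)(C)C(C)(C)C)/C=C(\C)C[C@H](OCc2ccc(OC)cc2)/C=C(\C)CC[C@@H]1C(=C)CO[Si](C)(C)C(C)(C)C | intermediate (not isolated)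
40 | C18 chloride, C2-OTES | CC[Si](CC)(CC)O[C@H]1/C=C(\CCl)C[C@H](O[Si](C)(C)C(C)(C)C)/C=C(\C)C[C@H](OCc2ccc(OC)cc2)/C=C(\C)CC[C@@H]1C(=C)CO[Si](C)(C)C(C)(C)C | intermediate
41 | C18-methyl carbocycle, C2-OTES | CC[Si](CC)(CC)O[C@H]1/C=C(\C)C[C@H](O[Si](C)(C)C(C)(C)C)/C=C(\C)C[C@H](OCc2ccc(OC)cc2)/C=C(\C)CC[C@@H]1C(=C)CO[Si](C)(C)C(C)(C)C | intermediate
42 | C2-OH/C16-OH diol | O[C@H]1/C=C(\C)C[C@H](O[Si](C)(C)C(C)(C)C)/C=C(\C)C[C@H](OCc2ccc(OC)cc2)/C=C(\C)CC[C@@H]1C(=C)CO | intermediate
43 | C16 enal, C2-OH | O[C@H]1/C=C(\C)C[C@H](O[Si](C)(C)C(C)(C)C)/C=C(\C)C[C@H](OCc2ccc(OC)cc2)/C=C(\C)CC[C@@H]1C(=C)C=O | intermediate (not isolated)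
44 | C16 lactol | C=C1C(O)O[C@H]2/C=C(\C)C[C@H](O[Si](C)(C)C(C)(C)C)/C=C(\C)C[C@H](OCc3ccc(OC)cc3)/C=C(\C)CC[C@H]12 | intermediate (not isolated)
45 | α-methylene lactone, C6-OTBS, C10-OPMB | C=C1C(=O)O[C@H]2/C=C(\C)C[C@H](O[Si](C)(C)C(C)(C)C)/C=C(\C)C[C@H](OCc3ccc(OC)cc3)/C=C(\C)CC[C@H]12 | intermediate
46 | C6 alcohol, C10-OPMB | C=C1C(=O)O[C@H]2/C=C(\C)C[C@H](O)/C=C(\C)C[C@H](OCc3ccc(OC)cc3)/C=C(\C)CC[C@H]12 | intermediate
47 | C6 acetate, C10-OPMB | C=C1C(=O)O[C@H]2/C=C(\C)C[C@H](OC(C)=O)/C=C(\C)C[C@H](OCc3ccc(OC)cc3)/C=C(\C)CC[C@H]12 | intermediate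
48 | CNP0168244.1 | C=C1C(=O)O[C@H]2/C=C(\C)C[C@H](OC(C)=O)/C=C(\C)C[C@H](O)/C=C(\C)CC[C@H]12 | target

## Step count and risks

Total: 29 steps. Longest linear sequence: 29 steps, from 1 to 48; compounds 3, 21 and 29 are bought and enter directly.

**Step 21, ring-closing metathesis across the macrolactone.** The alkylidene at C3 may fail to reach the C4 methylene because the 15-membered lactone resists rotating its ester into the small-ring lactone arrangement, so that intermolecular metathesis through the C2 vinyl group takes over. The fallback forms the butenolide on an open chain and closes the carbocycle afterwards at C6–C7. It sets out from PMB ether 24. Carboalumination as in step 14, with iodinolysis of alkenylalane 25 (I2, THF), would give the (E)-vinyl iodide F1, and PPTS/MeOH would free C2-OH to give the alcohol F2. The acid partner comes from commercial 3-methylideneoxolan-2-one: LiOH opening gives lithium 4-hydroxy-2-methylidenebutanoate F3, and silylation (Et3SiCl, imidazole, aqueous work-up to hydrolyse the silyl ester) gives 2-methylidene-4-(triethylsilyloxy)butanoic acid F4. Steglich esterification (N,N′-diisopropylcarbodiimide, DMAP) of F2 with F4 gives the open-chain acrylate F5. Ring-closing metathesis with the same ruthenium catalyst, now on an unconstrained diene ester and with the vinyl iodide inert, should give the butenolide F6. PPTS/MeOH removes the primary TES ether to give the alcohol F7, and Dess–Martin oxidation gives the aldehyde F8. An intramolecular Nozaki–Hiyama–Kishi reaction (CrCl2, catalytic NiCl2, DMSO/THF, high dilution) joins C7 to C6 and gives the macrocyclic allylic alcohol F9. TBSOTf/2,6-lutidine on the (6S)-alcohol returns the route to compound 36; a wrong C6 epimer would be corrected by MnO2 oxidation and oxazaborolidine-catalysed borane reduction.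

**Step 20, macrolactonisation.** Oligomerisation may compete, acyl transfer to the hindered C2 hydroxyl may stall, and DMAP may add to the activated acrylate. The fallback makes the ester bimolecularly and closes the 15-membered lactone by forming C5–C6. It sets out from enal 28. PPTS/MeOH gives the C2-hydroxy enal F10. Acylation with 2-(bromomethyl)acryloyl chloride (from commercial 2-(bromomethyl)acrylic acid and (COCl)2) and 2,6-lutidine gives the bromo ester F11. Intramolecular Nozaki–Hiyama–Kishi allylation under the catalytic asymmetric conditions of step 16 at high dilution should give the macrocyclic hydroxy lactone F12; its C6 oxygen stays bound to zirconium until work-up, so it should not take over the acyl group. TBSOTf/2,6-lutidine then gives compound 35.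

**Step 16, asymmetric 2-(ethoxycarbonyl)allylation.** Facial selectivity may be poor with the β,β-disubstituted enal, or the γ-hydroxy ester may lactonise onto C18 before it is silylated. The fallback sets C6 with the propargylboration already used in step 12 and makes the acrylate afterwards by carbonylation. It sets out from enal 28. Allenylboronate 21 with (S)-TRIP should give, through the pinacol borate F13, the (6S)-homopropargylic alcohol F14, and TBSOTf/2,6-lutidine gives the silyl ether F15. Palladium-catalysed Markovnikov hydroethoxycarbonylation of the terminal alkyne (Pd(OAc)2, 2-pyridyldiphenylphosphine, catalytic CH3SO3H, CO, EtOH) then gives the 2-substituted acrylate 31 directly, so no free γ-hydroxy ester is ever present.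

Further compounds
F1 | step 21 | (E)-vinyl iodide (I on C7) from 24 | I/C=C(\C)C[C@H](OCc1ccc(OC)cc1)/C=C(\C)CC[C@@H]([C@H](C=C)O[Si](CC)(CC)CC)C(=C)CO[Si](C)(C)C(C)(C)C
F2 | step 21 | C2-hydroxy vinyl iodide | I/C=C(\C)C[C@H](OCc1ccc(OC)cc1)/C=C(\C)CC[C@@H]([C@H](C=C)O)C(=C)CO[Si](C)(C)C(C)(C)C
F3 | step 21 | lithium 4-hydroxy-2-methylidenebutanoate | [Li+].[O-]C(=O)C(=C)CCO
F4 | step 21 | 2-methylidene-4-(triethylsilyloxy)butanoic acid | C=C(CCO[Si](CC)(CC)CC)C(=O)O
F5 | step 21 | open-chain C2 acrylate ester of F2 with F4 | I/C=C(\C)C[C@H](OCc1ccc(OC)cc1)/C=C(\C)CC[C@@H]([C@H](C=C)OC(=O)C(=C)CCO[Si](CC)(CC)CC)C(=C)CO[Si](C)(C)C(C)(C)C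
F6 | step 21 | open-chain butenolide, C4 bearing CH2CH2OTES | I/C=C(\C)C[C@H](OCc1ccc(OC)cc1)/C=C(\C)CC[C@@H]([C@H]1OC(=O)C(CCO[Si](CC)(CC)CC)=C1)C(=C)CO[Si](C)(C)C(C)(C)C
F7 | step 21 | butenolide primary alcohol (C6-OH) | I/C=C(\C)C[C@H](OCc1ccc(OC)cc1)/C=C(\C)CC[C@@H]([C@H]1OC(=O)C(CCO)=C1)C(=C)CO[Si](C)(C)C(C)(C)C
F8 | step 21 | butenolide C6 aldehyde | I/C=C(\C)C[C@H](OCc1ccc(OC)cc1)/C=C(\C)CC[C@@H]([C@H]1OC(=O)C(CC=O)=C1)C(=C)CO[Si](C)(C)C(C)(C)C
F9 | step 21 | bridged butenolide with free (6S)-hydroxyl | O=C1O[C@H]2/C=C1/C[C@H](O)/C=C(\C)C[C@H](OCc3ccc(OC)cc3)/C=C(\C)CC[C@@H]2C(=C)CO[Si](C)(C)C(C)(C)C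
F10 | step 20 | C2-hydroxy C6 enal | O=C/C=C(\C)C[C@H](OCc1ccc(OC)cc1)/C=C(\C)CC[C@@H]([C@H](C=C)O)C(=C)CO[Si](C)(C)C(C)(C)C
F11 | step 20 | C2 2-(bromomethyl)acrylate of F10 | O=C/C=C(\C)C[C@H](OCc1ccc(OC)cc1)/C=C(\C)CC[C@@H]([C@H](C=C)OC(=O)C(=C)CBr)C(=C)CO[Si](C)(C)C(C)(C)C
F12 | step 20 | 15-membered macrolactone with free (6S)-hydroxyl | C=C[C@@H]1OC(=O)C(=C)C[C@H](O)/C=C(\C)C[C@H](OCc2ccc(OC)cc2)/C=C(\C)CC[C@@H]1C(=C)CO[Si](C)(C)C(C)(C)C
F13 | step 16 | C6 O-pinacol borate of F14 | C#CC[C@H](OB1OC(C)(C)C(C)(C)O1)/C=C(\C)C[C@H](OCc2ccc(OC)cc2)/C=C(\C)CC[C@@H]([C@H](C=C)O[Si](CC)(CC)CC)C(=C)CO[Si](C)(C)C(C)(C)C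
F14 | step 16 | (6S)-homopropargylic alcohol | C#CC[C@H](O)/C=C(\C)C[C@H](OCc1ccc(OC)cc1)/C=C(\C)CC[C@@H]([C@H](C=C)O[Si](CC)(CC)CC)C(=C)CO[Si](C)(C)C(C)(C)C
F15 | step 16 | C6-OTBS terminal alkyne | C#CC[C@H](O[Si](C)(C)C(C)(C)C)/C=C(\C)C[C@H](OCc1ccc(OC)cc1)/C=C(\C)CC[C@@H]([C@H](C=C)O[Si](CC)(CC)CC)C(=C)CO[Si](C)(C)C(C)(C)C
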